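**Retrosynthetic overview**
- The strategy rests on the ring C–C bond C8–C8′ (the two CH carbons of the oxolane), which joins two identical guaiacyl C6–C3 halves; C7/C7′ are the carbinol carbons and C9/C9′ the ring OCH2 carbons.
- 15 ⇐ debenzylation of 14 ⇐ inversion of one carbinol (C7′) by oxidation and CBS reduction ⇐ C2-symmetric diol 12 ⇐ acylative kinetic resolution of rac-11.
- 11 ⇐ oxolane ring by C9–O–C9′ closure of tetraol 7 with O7/O7′ silylated ⇐ hydride opening of dibenzyl bis-lactone 6.
- 4 ⇐ two molecules of ferulic acid 1: oxidative C8–C8′ radical coupling, then two lactonisations that form both C7–O bonds.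
- Ring order: both γ-lactone rings together in step 1 (opened again in step 3), then the oxolane ring in step 6.

Key step: step 1

Remark on the chemistry: lignan locants are used throughout; 3, 4 and 6–11 are racemates whose SMILES show the enantiomer carried on after step 8; (R)-BTM is assumed to acylate (R)-configured aryl carbinols, as it does with 1-arylalkanols.

**Step 1**
Reactants: 1 ferulic acid (two molecules)
Product: 4 rac-exo,exo-diaryl cis-fused bis-γ-lactone (8–8′ dehydrodiferulic acid dilactone), via ferulic acid phenoxyl radical 2 (not isolated), via bis(quinone methide) diacid 3 (not isolated)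
Conditions: FeCl3·6H2O (1.1 equiv per phenol), acetone/H2O, air, rt; precipitate filtered
Reagents that add atoms: none
Why: Fe(III) takes one electron from each phenol to give phenoxyl radical 2, whose spin density at C8 lets two radicals combine to the C8–C8′ bond of bis(quinone methide) 3; the closest known reaction type is the biomimetic oxidative dehydrodimerisation of 4-hydroxycinnamic acids to 8–8′ dilactones. Each carboxyl group then adds to C7 of the opposite quinone methide in a 5-exo-trig oxa-conjugate addition that rearomatises the ring, and the two additions close the two γ-lactone rings of a 3,7-dioxabicyclo[3.3.0]octanedione. C8 and C8′ are set in the radical coupling, and only the like (R*,R*) adduct 3 can close twice because the 5/5 bicycle must be cis-fused. C7 and C7′ are set in the conjugate additions, where the aryl groups take the convex exo face (H7 trans to H8), the less crowded arrangement that the reversible, acid-mediated addition can reach. The step needs 8–8′ coupling ahead of 8–5′, 8–O–4′ and 5–5′ coupling, and the free carboxylic acids secure it by trapping the 8–8′ adduct twice intramolecularly as a sparingly soluble dilactone; no chiral influence is present, so 4 forms as a racemate.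

**Step 2**
Reactants: 4 rac-bis-lactone; 5 benzyl bromide
Product: 6 rac-4,4′-di-O-benzyl bis-lactone
Conditions: BnBr (2.5 equiv), K2CO3 (3 equiv), DMF, 0 °C → rt
Reagents that add atoms: benzyl bromide (5), BrCc1ccccc1
Why: Williamson ether synthesis on the two phenols with a mild carbonate base, where excess bromide at low temperature is meant to let O-alkylation outrun base-induced 1,6-elimination of the lactone carboxylate from the p-hydroxybenzyl positions, and no stereocentre is touched.

**Step 3**
Reactants: 6 rac-di-O-benzyl bis-lactone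
Product: 7 rac-(7S,8R,8′R,7′S)-tetraol
Conditions: LiAlH4 (excess), THF, 0 °C → rt; Rochelle salt work-up
Reagents that add atoms: none
Why: Lithium aluminium hydride reduction of both γ-lactones cleaves only the acyl C–O bonds, so O7/O7′ stay on their carbons and C7, C8, C8′ and C7′ keep their configuration, while the benzyl ethers block quinone-methide formation that would cost the benzylic oxygens.

**Step 4**
Reactants: 7 rac-tetraol
Product: 8 rac-tetrakis-O-TBS ether
Conditions: TBSOTf (5 equiv), 2,6-lutidine, CH2Cl2, 0 °C
Reagents that add atoms: tert-butyldimethylsilyl trifluoromethanesulfonate (TBSOTf), CC(C)(C)[Si](C)(C)OS(=O)(=O)C(F)(F)F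
Why: Exhaustive O-silylation with a silyl triflate and a hindered pyridine base covers all four hydroxyls, including the hindered benzylic ones, without any need for selectivity.

**Step 5**
Reactants: 8 rac-tetrakis-O-TBS ether
Product: 9 rac-7,7′-bis-O-TBS-9,9′-diol
Conditions: HF·pyridine, pyridine, THF, 0 °C
Reagents that add atoms: none
Why: Selective desilylation rests on the large rate difference between primary and hindered secondary benzylic TBS ethers towards pyridine-buffered HF, which frees the 9,9′-diol while the buffered medium avoids ionisation at the electron-rich benzylic carbons.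

**Step 6**
Reactants: 9 rac-7,7′-bis-O-TBS-9,9′-diol
Product: 10 rac-trans-3,4-disubstituted oxolane bis-TBS ether
Conditions: PPh3 (1.3 equiv), DIAD (1.3 equiv), THF, 0 °C → rt
Reagents that add atoms: none
Why: Mitsunobu cyclodehydration of a primary 1,4-diol, in which one CH2OH is activated on phosphorus and displaced by the other in a 5-exo-tet SN2 reaction at a CH2 carbon, so no stereocentre is involved, the C8/C8′ substituents end up trans on the oxolane, and the silylated O7/O7′ cannot compete for ring closure.

**Step 7**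
Reactants: 10 rac-oxolane bis-TBS ether
Product: 11 rac-(7S,7′S,8R,8′R)-C2-symmetric diol
Conditions: TBAF (3 equiv), THF, 0 °C → rt
Reagents that add atoms: none
Why: Fluoride-induced desilylation (strong Si–F bond) frees both benzylic carbinols under non-acidic conditions that leave the benzyl ethers and the oxolane untouched.

**Step 8**
Reactants: 11 rac-C2-symmetric diol
Product: 12 (7S,7′S,8R,8′R)-C2-symmetric diol, single enantiomer (recovered unacylated)
Conditions: (R)-BTM (10 mol %), (i-PrCO)2O (1.2 equiv), i-Pr2NEt, Na2SO4, CHCl3, 0 °C, run past half conversion of the carbinol groups; chromatography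
Reagents that add atoms: none
Why: Acylative kinetic resolution with a chiral isothiourea acyl-transfer catalyst, which recognises aryl carbinols through π-stacking of the aryl group on the acylated catalyst and keeps its selectivity with α-branched carbinols, so (R)-BTM esterifies the (7R,7′R)-enantiomer at both sites while the (7S,7′S)-diol is recovered, its purity raised by the twofold selection.

**Step 9**
Reactants: 12 (7S,7′S,8R,8′R)-diol
Product: 13 (7S,8R,8′R)-7-hydroxy-7′-ketone
Conditions: Dess–Martin periodinane (1.0 equiv), pyridine, CH2Cl2, 0 °C; recovered 12 recycled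
Reagents that add atoms: none
Why: Dess–Martin oxidation with one equivalent of oxidant converts one of the two homotopic benzylic carbinols into the aryl ketone (statistical mono-oxidation with recovery of diol), and the buffered neutral medium avoids epimerisation at C8′ and β-elimination of the ring oxygen.

**Step 10**
Reactants: 13 hydroxy ketone
Product: 14 (7S,8R,8′R,7′R)-diol, phenols benzylated
Conditions: (S)-Me-CBS (1.0 equiv), BH3·SMe2 (3 equiv), THF, −20 °C; MeOH quench
Reagents that add atoms: none
Why: Corey–Bakshi–Shibata reduction, in which the (S)-oxazaborolidine–borane complex treats the aryl group as the large substituent and gives the (R)-carbinol at C7′ (the sense of acetophenone to (R)-1-phenylethanol), the epimer of the centre removed in step 9, so reagent control has to override the expected Felkin–Anh preference of the ketone for the 7′S epimer.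

**Step 11**
Reactants: 14 di-O-benzyl (7S,8R,8′R,7′R)-diol
Product: 15 target, CNP0157038.2
Conditions: H2 (1 atm), 10% Pd/C, EtOAc, rt
Reagents that add atoms: none
Why: Catalytic hydrogenolysis of the two aryl benzyl ethers over palladium in a neutral solvent at 1 atm, where ArO–CH2Ph cleavage is much faster than hydrogenolysis of the secondary benzylic C–OH bonds, so both carbinols and all four stereocentres are kept.

**Compound list**
1 | ferulic acid, (E)-3-(4-hydroxy-3-methoxyphenyl)prop-2-enoic acid | COc1cc(/C=C/C(=O)O)ccc1O | starting material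
2 | ferulic acid phenoxyl radical (not isolated) | COc1cc(/C=C/C(=O)O)ccc1[O] | intermediate
3 | rac-(2R,3R)-2,3-bis[(3-methoxy-4-oxocyclohexa-2,5-dien-1-ylidene)methyl]butanedioic acid, 8–8′ bis(quinone methide) diacid, exocyclic alkene geometry undefined (not isolated) | COC1=CC(=C[C@@H](C(=O)O)[C@H](C(=O)O)C=C2C=CC(=O)C(OC)=C2)C=CC1=O | intermediate
4 | rac-(3S,3aS,6S,6aS)-3,6-bis(4-hydroxy-3-methoxyphenyl)tetrahydrofuro[3,4-c]furan-1,4-dione, cis-fused, both aryl groups exo | COc1cc(ccc1O)[C@H]1OC(=O)[C@H]2[C@@H]1C(=O)O[C@@H]2c1ccc(O)c(OC)c1 | intermediate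
5 | benzyl bromide | BrCc1ccccc1 | starting material
6 | rac-(3S,3aS,6S,6aS)-3,6-bis(4-benzyloxy-3-methoxyphenyl)tetrahydrofuro[3,4-c]furan-1,4-dione | COc1cc(ccc1OCc1ccccc1)[C@H]1OC(=O)[C@H]2[C@@H]1C(=O)O[C@@H]2c1ccc(OCc2ccccc2)c(OC)c1 | intermediate
7 | rac-(1S,2R,3R,4S)-1,4-bis(4-benzyloxy-3-methoxyphenyl)-2,3-bis(hydroxymethyl)butane-1,4-diol | COc1cc([C@@H](O)[C@@H](CO)[C@H](CO)[C@H](O)c2ccc(OCc3ccccc3)c(OC)c2)ccc1OCc1ccccc1 | intermediate
8 | rac-tetrakis-O-(tert-butyldimethylsilyl) ether of 7 | COc1cc([C@@H](O[Si](C)(C)C(C)(C)C)[C@@H](CO[Si](C)(C)C(C)(C)C)[C@H](CO[Si](C)(C)C(C)(C)C)[C@H](O[Si](C)(C)C(C)(C)C)c2ccc(OCc3ccccc3)c(OC)c2)ccc1OCc1ccccc1 | intermediate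
9 | rac-(2R,3R)-2,3-bis[(S)-(4-benzyloxy-3-methoxyphenyl)(tert-butyldimethylsilyloxy)methyl]butane-1,4-diol | COc1cc([C@@H](O[Si](C)(C)C(C)(C)C)[C@@H](CO)[C@H](CO)[C@H](O[Si](C)(C)C(C)(C)C)c2ccc(OCc3ccccc3)c(OC)c2)ccc1OCc1ccccc1 | intermediate
10 | rac-(3R,4R)-3,4-bis[(S)-(4-benzyloxy-3-methoxyphenyl)(tert-butyldimethylsilyloxy)methyl]oxolane | COc1cc([C@@H](O[Si](C)(C)C(C)(C)C)[C@H]2COC[C@@H]2[C@H](O[Si](C)(C)C(C)(C)C)c2ccc(OCc3ccccc3)c(OC)c2)ccc1OCc1ccccc1 | intermediate
11 | rac-(S,S)-[(3R,4R)-oxolane-3,4-diyl]bis[(4-benzyloxy-3-methoxyphenyl)methanol] (racemate) | COc1cc([C@@H](O)[C@H]2COC[C@@H]2[C@H](O)c2ccc(OCc3ccccc3)c(OC)c2)ccc1OCc1ccccc1 | intermediate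
12 | (S,S)-[(3R,4R)-oxolane-3,4-diyl]bis[(4-benzyloxy-3-methoxyphenyl)methanol] (single enantiomer) | COc1cc([C@@H](O)[C@H]2COC[C@@H]2[C@H](O)c2ccc(OCc3ccccc3)c(OC)c2)ccc1OCc1ccccc1 | intermediate
13 | [(3R,4R)-4-[(S)-(4-benzyloxy-3-methoxyphenyl)(hydroxy)methyl]oxolan-3-yl](4-benzyloxy-3-methoxyphenyl)methanone | COc1cc([C@@H](O)[C@H]2COC[C@@H]2C(=O)c2ccc(OCc3ccccc3)c(OC)c2)ccc1OCc1ccccc1 | intermediate
14 | (S)-(4-benzyloxy-3-methoxyphenyl)[(3R,4R)-4-[(R)-(4-benzyloxy-3-methoxyphenyl)(hydroxy)methyl]oxolan-3-yl]methanol | COc1cc([C@@H](O)[C@H]2COC[C@@H]2[C@@H](O)c2ccc(OCc3ccccc3)c(OC)c2)ccc1OCc1ccccc1 | intermediate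
15 | 4-[(S)-hydroxy[(3R,4R)-4-[(R)-hydroxy(4-hydroxy-3-methoxyphenyl)methyl]oxolan-3-yl]methyl]-2-methoxyphenol, (7S,8R,8′R,7′R) | COc1cc([C@@H](O)[C@H]2COC[C@@H]2[C@@H](O)c2ccc(O)c(OC)c2)ccc1O | target

**Step count**
Total: 11 steps. Longest linear sequence: 11 steps from ferulic acid 1.

**Steps most likely to fail**

1. Step 8 (kinetic resolution). Both groups at each carbinol are bulky, so acyl transfer may be slow and the discrimination between the enantiomers too small to return 12 in high enantiomeric purity at a useful recovery. The fallback sets out from 11 and comes back at 12. Racemic 11 is acylated at both carbinols with (1S,4R)-camphanic chloride (Et3N, DMAP, CH2Cl2). This gives two diastereomers: the bis[(1S,4R)-camphanate] of the (7S,7′S,8R,8′R)-diol F1 and the bis[(1S,4R)-camphanate] of the (7R,7′R,8S,8′S)-diol F2. They are separated by chromatography or crystallisation, and F1 is cleaved with K2CO3 in methanol to 12.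

2. Step 10 (CBS reduction). Reagent control opposes the inherent Felkin–Anh bias, and the aryl and α-branched ring substituents of the ketone differ little in size, so facial selectivity may be poor and the reduction may largely return 12. The fallback sets out from 12, bypasses 13 and comes back at 14. A Mitsunobu inversion at one of the two equivalent carbinols (4-nitrobenzoic acid 1 equiv, PPh3, DIAD, toluene, −20 °C) should give the inverted (7S,8R,8′R,7′R)-7′-O-(4-nitrobenzoyl) mono-ester F3. Methanolysis (K2CO3, MeOH) then releases 14.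

3. Step 1 (key step). Radical coupling at C5 or through the phenol oxygen, unlike (meso) C8–C8′ coupling and further oxidation of the phenolic product may leave little dilactone. The fallback replaces starting material 1 and comes back at 4. Commercial 5-bromovanillin F4 is condensed with malonic acid (pyridine, piperidine, 90 °C, Knoevenagel–Doebner) to 5-bromoferulic acid F5. Its blocked C5 shuts off 8–5′ and 5–5′ coupling, as the 5-methoxy group does in sinapic acid. FeCl3 oxidation as in step 1 should then give the rac-5,5′-dibromo bis-lactone F6, and radical hydrodebromination (Bu3SnH, AIBN, dioxane, 90 °C) returns 4.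

**Further compounds**
F1 | step 8 | bis[(1S,4R)-camphanate] of the (7S,7′S,8R,8′R)-diol | COc1cc([C@@H](OC(=O)[C@@]45CC[C@@](C)(C(=O)O4)C5(C)C)[C@H]2COC[C@@H]2[C@H](OC(=O)[C@@]45CC[C@@](C)(C(=O)O4)C5(C)C)c2ccc(OCc3ccccc3)c(OC)c2)ccc1OCc1ccccc1
F2 | step 8 | bis[(1S,4R)-camphanate] of the (7R,7′R,8S,8′S)-diol | COc1cc([C@H](OC(=O)[C@@]45CC[C@@](C)(C(=O)O4)C5(C)C)[C@@H]2COC[C@H]2[C@@H](OC(=O)[C@@]45CC[C@@](C)(C(=O)O4)C5(C)C)c2ccc(OCc3ccccc3)c(OC)c2)ccc1OCc1ccccc1
F3 | step 10 | (7S,8R,8′R,7′R)-7′-O-(4-nitrobenzoyl) mono-ester of the di-O-benzyl diol | COc1cc([C@@H](O)[C@H]2COC[C@@H]2[C@@H](OC(=O)c2ccc(cc2)[N+](=O)[O-])c2ccc(OCc3ccccc3)c(OC)c2)ccc1OCc1ccccc1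
F4 | step 1 | 5-bromovanillin (commercial input) | COc1cc(C=O)cc(Br)c1O
F5 | step 1 | 5-bromoferulic acid | COc1cc(/C=C/C(=O)O)cc(Br)c1O
F6 | step 1 | rac-5,5′-dibromo exo,exo-diaryl bis-lactone | COc1cc(cc(Br)c1O)[C@H]1OC(=O)[C@H]2[C@@H]1C(=O)O[C@@H]2c1cc(Br)c(O)c(OC)c1
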